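**Plan**

- Retrosynthetic cuts, in this order: the C2–C3 bond of the dihydrofuran fused to ring A (carbene C–H insertion), the ring A–C(=O) bond (aryllithium acylation), the ring A–C8 bond of the seven-membered ring (Friedel–Crafts), the stilbene C–C bond (Heck), the C2–C3 bond of the ring B dihydrofuran (same insertion), and the ring B–C(=O) bond (Friedel–Crafts acylation).
- Forward order: benzophenone, ring B dihydrofuran, stilbene, seven-membered ring (closed while ring A is still symmetric, so only one regiochemistry is possible), ring A ketone, differentiation of the two ring A oxygens, ring A dihydrofuran, global demethylation.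
- Stereochemistry: C3 of each dihydrofuran comes from the chiral catalyst Rh2(PTAD)4; C2 of each comes from acid equilibration to trans; the diaryl methine C8 comes from substrate control in the cationic ring closure.
- Feature that makes the key event possible: in the dihydrofuran on ring A, C3 is a methine between two aryl rings (ring A and the 3,5-dioxyphenyl ring), so it can be a diaryl carbene carbon. C2 is an oxygen-bound CH with a 4-oxyphenyl group, so it can be the benzylic CH2 of a 4-methoxybenzyl ether on the ring A oxygen, sitting 1,5 to that carbene carbon.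

Key step: step 11

Catalyst note: Rh2(PTAD)4 (dirhodium tetrakis[(1-adamantyl)(phthalimido)acetate]) is used in both insertions; the antipode that delivers the 3S sense in each is assigned by a test reaction.

Naming note: "core" means (1S,8S,16S)-8-(2,4-dimethoxyphenyl)-12-methoxy-16-(4-methoxyphenyl)-15-oxatetracyclo[8.6.1.0(2,7).0(14,17)]heptadeca-2,4,6,10,12,14(17)-hexaene. C1 and C16 are C3 and C2 of the ring B dihydrofuran, C8 is the diaryl methine, C9 is the CH2, and C2–C7 is ring A. C4, C5 and C6 are the substituted positions of ring A, with C6 next to C7, which carries C8.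

**Route**

Step 1
Reactants: 1 4-bromo-3,5-dimethoxybenzoic acid; 2 1-bromo-3,5-dimethoxybenzene
Product: 5 (2-bromo-6-hydroxy-4-methoxyphenyl)(4-bromo-3,5-dimethoxyphenyl)methanone, via acid chloride 3 (not isolated), via dimethoxy ketone 4 (not isolated)
Conditions: (COCl)2, DMF (cat.), CH2Cl2, rt; then 2, AlCl3 (3 equiv), CH2Cl2, 0 → 40 °C
Reagents that add atoms: none
Why: Friedel–Crafts acylation of 2 should occur para to one methoxy group and ortho to the other (between Br and OMe, the usual site of electrophilic attack on this arene), and excess AlCl3 should then cleave only the methoxy group ortho to the new carbonyl by chelation.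

Step 2
Reactants: 5; 6 4-methoxybenzyl chloride
Product: 7 {2-bromo-4-methoxy-6-[(4-methoxyphenyl)methoxy]phenyl}(4-bromo-3,5-dimethoxyphenyl)methanone
Conditions: K2CO3, NaI (cat.), DMF, 60 °C
Reagents that add atoms: none
Why: Williamson etherification of the phenol installs the benzylic CH2 that becomes C2 of the first dihydrofuran.

Step 3
Reactants: 7
Product: 8 hydrazone of 7 (C=N–NH2 in place of C=O)
Conditions: N2H4·H2O (10 equiv), AcOH (cat.), EtOH, 90 °C, sealed tube
Reagents that add atoms: hydrazine (as hydrate), NN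
Why: Acid-catalysed hydrazone formation with a small alpha-effect nucleophile should proceed despite the two ortho substituents because the second aryl ring is unhindered.

Step 4
Reactants: 8
Product: 11 (2S,3S)-4-bromo-3-(4-bromo-3,5-dimethoxyphenyl)-6-methoxy-2-(4-methoxyphenyl)-2,3-dihydro-1-benzofuran (trans), via diazo compound 9 (not isolated), via cis dihydrobenzofuran 10 (not isolated)
Conditions: MnO2 (8 equiv), CH2Cl2, 0 °C, filter; Rh2(PTAD)4 (1 mol %, antipode giving 3S), 0 °C → rt; then TFA (5 equiv), rt
Reagents that add atoms: none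
Why: MnO2 dehydrogenates the hydrazone to the diaryldiazomethane, the chiral rhodium carboxylate converts it into a donor/donor carbene that inserts 1,5 into the benzylic C–H of the ether (intramolecular carbene C–H insertion) with the catalyst setting C3 (S) and the cis ring forming first, and TFA then equilibrates C2 through the 4-methoxybenzylic cation to the more stable trans isomer.

Step 5
Reactants: 11; 12 2,4-dimethoxystyrene
Product: 13 (2S,3S)-3-(4-bromo-3,5-dimethoxyphenyl)-4-[(E)-2-(2,4-dimethoxyphenyl)ethenyl]-6-methoxy-2-(4-methoxyphenyl)-2,3-dihydro-1-benzofuran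
Conditions: Pd(OAc)2 (5 mol %), P(o-tol)3 (12 mol %), K2CO3, DMF, 100 °C
Reagents that add atoms: none
Why: Mizoroki–Heck reaction in which oxidative addition should prefer the C4 bromide over the electron-rich bromide flanked by two methoxy groups, and syn insertion followed by syn beta-hydride elimination gives the E-stilbene.

Step 6
Reactants: 13
Product: 14 5-bromo-4,6-dimethoxy core
Conditions: TFA (10 equiv), CH2Cl2 (0.005 M), 0 °C → rt
Reagents that add atoms: none
Why: Protonation of the stilbene at the carbon next to ring B gives the 2,4-dimethoxybenzylic cation, which an ortho position of the still symmetric ring A captures in a seven-membered Friedel–Crafts closure (both positions equivalent, hence one regioisomer), and the C3 centre should steer the aryl group into the pseudo-equatorial position that corresponds to 8S, as is known for stilbenes of the epsilon-viniferin type.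

Step 7
Reactants: 14; 15 3,5-dimethoxybenzoyl chloride
Product: 17 5-(3,5-dimethoxybenzoyl)-4,6-dimethoxy core, via aryllithium 16 (not isolated)
Conditions: n-BuLi (1.05 equiv), THF, −78 °C; then addition to 15 (2 equiv), THF, −78 → 0 °C
Reagents that add atoms: none
Why: Bromine–lithium exchange at the bromide between two methoxy groups is fast at −78 °C, and the hindered aryllithium should be acylated only once because the product ketone is too shielded for a second addition.

Step 8
Reactants: 17
Product: 18 5-(3,5-dimethoxybenzoyl)-6-hydroxy-4-methoxy core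
Conditions: BCl3 (1.5 equiv), CH2Cl2, −78 → −20 °C; aq. NaHCO3
Reagents that add atoms: none
Why: Chelation-controlled ether cleavage by BCl3 removes one methoxy group ortho to the ketone, and the C6 methoxy group, flanked on both sides (ketone and the C7 carbon that bears C8) and twisted out of conjugation, should react before the C4 methoxy group.

Step 9
Reactants: 18; 6 4-methoxybenzyl chloride
Product: 19 5-(3,5-dimethoxybenzoyl)-4-methoxy-6-[(4-methoxyphenyl)methoxy] core
Conditions: Cs2CO3, NaI (cat.), DMF, 50 °C
Reagents that add atoms: none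
Why: Williamson etherification places the 4-methoxybenzyl group on the oxygen that becomes the ring oxygen of the second dihydrofuran.

Step 10
Reactants: 19
Product: 20 hydrazone of 19 (C=N–NH2 in place of C=O)
Conditions: N2H4·H2O (20 equiv), AcOH (cat.), n-BuOH, 110 °C, sealed tube
Reagents that add atoms: hydrazine (as hydrate), NN
Why: Hydrazone formation under forcing, acid-catalysed conditions should overcome the two ortho alkoxy groups because the 3,5-dimethoxyphenyl side of the carbonyl is open.

Step 11
Reactants: 20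
Product: 23 octamethyl ether of the target (core with 4-OMe, fused across C5–C6, oxygen on C6, to a trans-2,3-dihydrofuran whose C2 (S) bears 4-methoxyphenyl and whose C3 (S) bears 3,5-dimethoxyphenyl), via diazo compound 21 (not isolated), via cis dihydrofuran 22 (not isolated)
Conditions: MnO2 (10 equiv), CH2Cl2, 0 °C, filter; Rh2(PTAD)4 (2 mol %, antipode giving 3S in the new dihydrofuran), 0 °C → rt; then TFA (5 equiv), rt
Reagents that add atoms: none
Why: MnO2 dehydrogenates the hydrazone to diaryldiazomethane 21, which the rhodium carboxylate converts with loss of N2 into a donor/donor carbene at the future C3; the carbene carbon inserts into one benzylic C–H of the 4-methoxybenzyl ether on the neighbouring ring A oxygen through a hydride-shift-like three-centre transition state, so that C3 receives the hydrogen and the C2–C3 bond forms. The closest known reaction type is the intramolecular C–H insertion of donor/donor rhodium carbenes into benzyl aryl ethers, which gives 2,3-diaryl-2,3-dihydrobenzofurans. The dihydrofuran closes as a five-membered ring by 1,5-insertion (carbene carbon, two ring A carbons, oxygen, benzylic carbon). C3 (S) is set by the chiral carboxylate ligands of the catalyst, which should override the remote centres of the core; C2 first arises cis to it from the insertion geometry and is then equilibrated by TFA through the ring-opened 4-methoxybenzylic cation to the trans (2S) arrangement. The step needs site selectivity between the benzylic CH2 and the methyl C–H bonds of the methoxy group at the other ortho position, and the benzylic, oxygen-bound, 4-methoxyphenyl-activated C–H is expected to react far faster; it also needs chemoselectivity over attack on the electron-rich arenes, which the low electrophilicity of a diaryl carbene should secure.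

Step 12
Reactants: 23
Product: 24 CNP0154774.1 (target)
Conditions: BBr3 (24 equiv), CH2Cl2, −78 °C → rt; MeOH, then H2O
Reagents that add atoms: none
Why: Lewis-acid demethylation with BBr3 should cleave all eight aryl methyl ethers while leaving the trans-dihydrobenzofurans and the five stereocentres intact.

**Compound list**

1 | 4-bromo-3,5-dimethoxybenzoic acid | COc1cc(cc(OC)c1Br)C(=O)O | starting material
2 | 1-bromo-3,5-dimethoxybenzene | COc1cc(Br)cc(OC)c1 | starting material
3 | 4-bromo-3,5-dimethoxybenzoyl chloride (formed in situ) | COc1cc(cc(OC)c1Br)C(=O)Cl | intermediate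
4 | (2-bromo-4,6-dimethoxyphenyl)(4-bromo-3,5-dimethoxyphenyl)methanone (formed in situ) | COc1cc(cc(OC)c1Br)C(=O)c1c(Br)cc(OC)cc1OC | intermediate
5 | (2-bromo-6-hydroxy-4-methoxyphenyl)(4-bromo-3,5-dimethoxyphenyl)methanone | COc1cc(cc(OC)c1Br)C(=O)c1c(Br)cc(OC)cc1O | intermediate
6 | 4-methoxybenzyl chloride | COc1ccc(CCl)cc1 | starting material
7 | {2-bromo-4-methoxy-6-[(4-methoxyphenyl)methoxy]phenyl}(4-bromo-3,5-dimethoxyphenyl)methanone | COc1cc(cc(OC)c1Br)C(=O)c1c(Br)cc(OC)cc1OCc1ccc(OC)cc1 | intermediate
8 | hydrazone of 7 | COc1cc(cc(OC)c1Br)C(=NN)c1c(Br)cc(OC)cc1OCc1ccc(OC)cc1 | intermediate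
9 | diaryldiazomethane from 8 (formed in situ) | COc1cc(cc(OC)c1Br)C(=[N+]=[N-])c1c(Br)cc(OC)cc1OCc1ccc(OC)cc1 | intermediate
10 | (2R,3S)-4-bromo-3-(4-bromo-3,5-dimethoxyphenyl)-6-methoxy-2-(4-methoxyphenyl)-2,3-dihydro-1-benzofuran (cis, formed in situ) | COc1cc(cc(OC)c1Br)[C@H]2c3c(Br)cc(OC)cc3O[C@H]2c2ccc(OC)cc2 | intermediate
11 | (2S,3S)-4-bromo-3-(4-bromo-3,5-dimethoxyphenyl)-6-methoxy-2-(4-methoxyphenyl)-2,3-dihydro-1-benzofuran (trans) | COc1cc(cc(OC)c1Br)[C@H]2c3c(Br)cc(OC)cc3O[C@@H]2c2ccc(OC)cc2 | intermediate
12 | 2,4-dimethoxystyrene | C=Cc1ccc(OC)cc1OC | starting material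
13 | (2S,3S)-3-(4-bromo-3,5-dimethoxyphenyl)-4-[(E)-2-(2,4-dimethoxyphenyl)ethenyl]-6-methoxy-2-(4-methoxyphenyl)-2,3-dihydro-1-benzofuran | COc1cc(cc(OC)c1Br)[C@H]2c3c(/C=C/c4ccc(OC)cc4OC)cc(OC)cc3O[C@@H]2c2ccc(OC)cc2 | intermediate
14 | 5-bromo-4,6-dimethoxy core | Brc1c(OC)c4c(cc1OC)[C@H]2c3c(cc(OC)cc3O[C@@H]2c2ccc(OC)cc2)C[C@H]4c2ccc(OC)cc2OC | intermediate
15 | 3,5-dimethoxybenzoyl chloride | COc1cc(cc(OC)c1)C(=O)Cl | starting material
16 | 5-lithio-4,6-dimethoxy core (formed in situ) | [Li]c1c(OC)c4c(cc1OC)[C@H]2c3c(cc(OC)cc3O[C@@H]2c2ccc(OC)cc2)C[C@H]4c2ccc(OC)cc2OC | intermediate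
17 | 5-(3,5-dimethoxybenzoyl)-4,6-dimethoxy core | O=C(c1cc(OC)cc(OC)c1)c1c(OC)c4c(cc1OC)[C@H]2c3c(cc(OC)cc3O[C@@H]2c2ccc(OC)cc2)C[C@H]4c2ccc(OC)cc2OC | intermediate
18 | 5-(3,5-dimethoxybenzoyl)-6-hydroxy-4-methoxy core | O=C(c1cc(OC)cc(OC)c1)c1c(O)c4c(cc1OC)[C@H]2c3c(cc(OC)cc3O[C@@H]2c2ccc(OC)cc2)C[C@H]4c2ccc(OC)cc2OC | intermediate
19 | 5-(3,5-dimethoxybenzoyl)-4-methoxy-6-[(4-methoxyphenyl)methoxy] core | O=C(c1cc(OC)cc(OC)c1)c1c(OCc5ccc(OC)cc5)c4c(cc1OC)[C@H]2c3c(cc(OC)cc3O[C@@H]2c2ccc(OC)cc2)C[C@H]4c2ccc(OC)cc2OC | intermediate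
20 | hydrazone of 19 | NN=C(c1cc(OC)cc(OC)c1)c1c(OCc5ccc(OC)cc5)c4c(cc1OC)[C@H]2c3c(cc(OC)cc3O[C@@H]2c2ccc(OC)cc2)C[C@H]4c2ccc(OC)cc2OC | intermediate
21 | diaryldiazomethane from 20 (formed in situ) | [N-]=[N+]=C(c1cc(OC)cc(OC)c1)c1c(OCc5ccc(OC)cc5)c4c(cc1OC)[C@H]2c3c(cc(OC)cc3O[C@@H]2c2ccc(OC)cc2)C[C@H]4c2ccc(OC)cc2OC | intermediate
22 | cis isomer of 23 (new dihydrofuran C2 R, C3 S; formed in situ) | COc1ccc([C@@H]2Oc3c4c(cc(OC)c3[C@@H]2c2cc(OC)cc(OC)c2)[C@H]2c3c(cc(OC)cc3O[C@@H]2c2ccc(OC)cc2)C[C@H]4c2ccc(OC)cc2OC)cc1 | intermediate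
23 | octamethyl ether of the target (new dihydrofuran C2 S, C3 S, trans) | COc1ccc([C@H]2Oc3c4c(cc(OC)c3[C@@H]2c2cc(OC)cc(OC)c2)[C@H]2c3c(cc(OC)cc3O[C@@H]2c2ccc(OC)cc2)C[C@H]4c2ccc(OC)cc2OC)cc1 | intermediate
24 | CNP0154774.1 | Oc1ccc([C@H]2Oc3c4c(cc(O)c3[C@@H]2c2cc(O)cc(O)c2)[C@H]2c3c(cc(O)cc3O[C@@H]2c2ccc(O)cc2)C[C@H]4c2ccc(O)cc2O)cc1 | target

**Count and risks**

Total step count: 12. Longest linear sequence: 12 steps (from 1 and 2 to 24).

Steps most likely to fail:

1. Step 11. The chiral catalyst and the chiral core may be mismatched, giving poor facial selectivity at C3, or the hindered carbene may be diverted into azine formation or insertion into the methyl C–H of the neighbouring methoxy group. The fallback sets out from 18. Acylation with 4-methoxybenzoyl chloride (Et3N, DMAP, CH2Cl2) gives the keto ester F3. Intramolecular reductive keto–ester coupling with low-valent titanium (TiCl3, Zn, DME, reflux; McMurry-type benzofuran synthesis) forms the same C2–C3 bond as the C=C bond of the 2,3-diarylbenzofuran F4. Ionic hydrogenation (Et3SiH, TFA, CH2Cl2) should give the trans-dihydrofuran as 23 together with the diastereomer inverted at both new centres F5, to be separated by chromatography. The route is rejoined at 23.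

2. Step 8. Regioselectivity may be lost, with the C4 methoxy group cleaved instead of the C6 one, or both cleaved. The fallback sets out from 17. Excess BCl3 (4 equiv, CH2Cl2, 0 °C → rt) cleaves both methoxy groups ortho to the ketone to give the 4,6-diol F1. Monomethylation (MeI, 1 equiv, K2CO3, acetone) should then occur at the less hindered C4 hydroxyl, because the C6 hydroxyl is shielded by the C8 methine and its aryl group. The route is rejoined at 18.

3. Step 10. The condensation may stall because two ortho alkoxy groups shield the carbonyl carbon. The fallback sets out from 18. The ortho-hydroxy ketone is condensed with hydrazine first (N2H4·H2O, EtOH, 80 °C), where the small phenol activates the carbonyl by hydrogen bonding, to give the hydroxy hydrazone F2. The phenoxide, far more nucleophilic than the hydrazone nitrogen, is then alkylated with 6 (K2CO3, acetone). The route is rejoined at 20.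

**Further compounds**

F1 | step 8 | 5-(3,5-dimethoxybenzoyl)-4,6-dihydroxy core | O=C(c1cc(OC)cc(OC)c1)c1c(O)c4c(cc1O)[C@H]2c3c(cc(OC)cc3O[C@@H]2c2ccc(OC)cc2)C[C@H]4c2ccc(OC)cc2OC
F2 | step 10 | hydrazone of 18 (6-hydroxy-4-methoxy core, C=N–NH2 in place of C=O) | NN=C(c1cc(OC)cc(OC)c1)c1c(O)c4c(cc1OC)[C@H]2c3c(cc(OC)cc3O[C@@H]2c2ccc(OC)cc2)C[C@H]4c2ccc(OC)cc2OC
F3 | step 11 | 4-methoxybenzoate ester of 18 (ester on the C6 oxygen) | O=C(c1cc(OC)cc(OC)c1)c1c(OC(=O)c5ccc(OC)cc5)c4c(cc1OC)[C@H]2c3c(cc(OC)cc3O[C@@H]2c2ccc(OC)cc2)C[C@H]4c2ccc(OC)cc2OC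
F4 | step 11 | benzofuran analogue of 23 (C2=C3 double bond in the ring A furan) | COc1ccc(-c2oc3c4c(cc(OC)c3c2-c2cc(OC)cc(OC)c2)[C@H]2c3c(cc(OC)cc3O[C@@H]2c2ccc(OC)cc2)C[C@H]4c2ccc(OC)cc2OC)cc1
F5 | step 11 | diastereomer of 23 with the new dihydrofuran C2 R, C3 R (trans) | COc1ccc([C@@H]2Oc3c4c(cc(OC)c3[C@H]2c2cc(OC)cc(OC)c2)[C@H]2c3c(cc(OC)cc3O[C@@H]2c2ccc(OC)cc2)C[C@H]4c2ccc(OC)cc2OC)cc1
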